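**Plan**

1. Cuts: the ten O–H bonds go back to acetates; the stilbene is cut at the aryl–CH= bond (Heck) into a left aryl bromide and a right vinyl-dihydrobenzofuran. In the left half the C8a–H/C7a–H bonds (benzofuran reduction), the C7b–aryl and C8b–aryl bonds (one-pot diarylation), the C7b=C8b alkene (McMurry), the ring A–benzofuran bond (Suzuki) and the furan ring are cut in turn; in the right half the C7d–C8d bond (carbene C–H insertion).
2. Enabling feature: in the seven-membered ring the neighbouring methines C7b (on ring A, 4-hydroxyphenyl) and C8b (on benzofuran ring B, 2-hydroxy-5-styrylphenyl) are cis-diarylated. This maps onto addition of two different aryl groups to one face of a ring-locked C7b=C8b stilbene.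
3. Forward, left: furan ring → biaryl → seven-membered ring → syn-diarylation → dihydrofuran → methyl-to-acetate exchange. Right: benzophenone → dihydrobenzofuran → acetate exchange → vinyl group. Heck union, then methanolysis.
4. Stereochemistry: C7b/C8b from face selection by a chiral ligand on Pd plus syn addition; C8a/C7a from the seven-ring conformation during C3 protonation and the thermodynamic trans ring; C8d from a chiral Rh(II) catalyst and C7d by acid epimerisation to trans; the E-alkene from the Heck step.

Key step: step 6

Remarks.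
- Locants: C7a = O–CH(aryl) of the ring-fused dihydrofuran; C8a = its neighbour, the CH bonded to rings A and B; C7b (on ring A) and C8b (on ring B) = the other two CH carbons of the seven-membered ring; C7d/C8d = positions 2/3 of the second dihydrobenzofuran. Ring A = the dioxygenated benzene ring fused only to the seven-membered ring; ring B = the benzene ring of the (dihydro)benzofuran.
- Assumption: the sense of induction of the chiral PyOx ligand (step 6) and of Rh2(PTAD)4 (step 12) has to be settled by experiment; the PyOx enantiomer that furnishes 13 is the one used. For Rh2(PTAD)4 the (S)-form is written and the antipode is used if the other face is delivered.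
- The phenols are carried as methyl ethers and exchanged for acetates before the Heck union, so that no Lewis acid meets the assembled stilbene–dihydrobenzofuran array.

**Step 1**
Reactants: 1 3-hydroxy-5-methoxybenzaldehyde
Product: 2 3-hydroxy-2-iodo-5-methoxybenzaldehyde
Conditions: NIS (1.0 equiv), TFA (10 mol %), MeCN, 0 °C → rt
Reagents that add atoms: N-iodosuccinimide, O=C1CCC(=O)N1I
Why: Electrophilic aromatic iodination; C2 is ortho to OH and para to OMe, the best combination of the three open sites (C6 is para to OH but ortho to the bulkier OMe, C4 lies between two oxygens), so the 2-iodo isomer should dominate and minor regioisomers are removed by chromatography.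

**Step 2**
Reactants: 2 3-hydroxy-2-iodo-5-methoxybenzaldehyde; 3 4-ethynylanisole
Product: 5 6-methoxy-2-(4-methoxyphenyl)benzofuran-4-carbaldehyde, via o-alkynylphenol 4 (not isolated)
Conditions: PdCl2(PPh3)2 (3 mol %), CuI (5 mol %), Et3N, DMF, rt → 70 °C
Reagents that add atoms: none
Why: Sonogashira coupling followed in the same pot by 5-endo-dig attack of the phenol on the alkyne (domino coupling–cycloisomerisation of an o-iodophenol), a standard route to 2-arylbenzofurans that tolerates the aldehyde.

**Step 3**
Reactants: 5 6-methoxy-2-(4-methoxyphenyl)benzofuran-4-carbaldehyde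
Product: 6 3-iodo-6-methoxy-2-(4-methoxyphenyl)benzofuran-4-carbaldehyde
Conditions: NIS, TFA (cat.), MeCN, rt
Reagents that add atoms: N-iodosuccinimide, O=C1CCC(=O)N1I
Why: Electrophilic iodination at C3, the enol-ether β-carbon conjugated with the 2-anisyl group and the most nucleophilic position of a 2-arylbenzofuran.

**Step 4**
Reactants: 7 2-bromo-4,6-dimethoxybenzaldehyde; 6 3-iodo-6-methoxy-2-(4-methoxyphenyl)benzofuran-4-carbaldehyde
Product: 9 3-(2-formyl-3,5-dimethoxyphenyl)-6-methoxy-2-(4-methoxyphenyl)benzofuran-4-carbaldehyde, via arylboronate 8 (not isolated)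
Conditions: B2pin2 (1.05 equiv), PdCl2(dppf) (3 mol %), KOAc, 1,4-dioxane, 90 °C; then 6, SPhos Pd G2 (3 mol %), aq. K3PO4, 80 °C
Reagents that add atoms: bis(pinacolato)diboron, CC1(C)OB(OC1(C)C)B1OC(C)(C)C(C)(C)O1 (its boron is carried by intermediate 8 only)
Why: One-pot Miyaura borylation of the aryl bromide and Suzuki–Miyaura coupling of the boronate with the more reactive aryl iodide; a bulky biaryl phosphine is used because the new biaryl bond has three ortho substituents.

**Step 5**
Reactants: 9 3-(2-formyl-3,5-dimethoxyphenyl)-6-methoxy-2-(4-methoxyphenyl)benzofuran-4-carbaldehyde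
Product: 10 benzofuran-fused tetramethoxy dibenzocycloheptene (the two CHO carbons of 9 joined as the cis C7b=C8b alkene; achiral)
Conditions: TiCl4, Zn, pyridine, THF, reflux; slow addition of 9 (high dilution)
Reagents that add atoms: none
Why: Intramolecular McMurry coupling (pinacol coupling on low-valent titanium, then deoxygenation) of a biaryl-type dialdehyde; the new alkene lies in a seven-membered ring and can only be cis.

**Step 6**
Reactants: 10 benzofuran-fused tetramethoxy dibenzocycloheptene; 11 4-methoxybenzenediazonium tetrafluoroborate; 12 (5-bromo-2-methoxyphenyl)boronic acid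
Product: 13 (7bS,8bS)-cis-7b-(4-methoxyphenyl)-8b-(5-bromo-2-methoxyphenyl)-7b,8b-dihydro-10
Conditions: Pd2(dba)3 (5 mol %), 5-CF3-t-BuPyOx (12 mol %, using the enantiomer that gives the 7bS,8bS product), NaHCO3, t-AmOH/DMF, 0 °C → rt; 12 added over 4 h
Reagents that add atoms: none
Why: Proposed new method: Pd(0) and diazonium salt 11 give a cationic (PyOx)Pd–anisyl species that adds syn across the ring-locked C7b=C8b alkene, the anisyl group bonding to C7b (the end whose positive character is stabilised by the ortho- and para-methoxy groups of ring A, whereas the oxygens of ring B are meta to C8b) and palladium to C8b, where it is held as an η3-benzyl on ring B; because aryl and metal entered from one face, the single hydrogen on C7b points away from palladium and the ring cannot turn it into reach, so the usual β-hydride exit is closed and the benzyl-palladium lives long enough to transmetalate with boronic acid 12 and form the C8b–aryl bond by reductive elimination with retention. The closest known chemistry is the Pd-catalysed three-component 1,2-diarylation of 1,3-dienes and of norbornene-type alkenes with aryldiazonium salts or aryl halides and arylboronic acids (π-allyl or β-hydrogen-free alkyl-palladium intermediates), together with enantioselective Heck–Matsuda arylation of cyclic alkenes under chiral N,N ligands; it has not been shown on a cyclic stilbene with two different aryl groups under enantiocontrol. No ring is closed. C7b (S) and C8b (S) are both fixed by which enantiotopic face of the stereocentre-free alkene the ligand-bound aryl-palladium attacks, and syn insertion plus stereoretentive reductive elimination make them cis. The step needs regioselectivity (electronic bias of ring A over ring B), syn-diastereoselectivity (no accessible β-hydrogen), enantioface selectivity (chiral PyOx ligand) and chemoselectivity for ArN2+ over the aryl bromide of 12 (oxidative addition of the diazonium salt is far faster at 0 °C) and over direct biaryl coupling (slow addition of 12).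

**Step 7**
Reactants: 13 (7bS,8bS)-cis-7b-(4-methoxyphenyl)-8b-(5-bromo-2-methoxyphenyl)-7b,8b-dihydro-10
Product: 14 (7aS,8aS,7bS,8bS)-7a,8a-dihydro-13 (trans-dihydrofuran; H-8a cis to the aryl groups on C7b and C8b)
Conditions: Et3SiH, TFA, CH2Cl2, 0 °C → rt
Reagents that add atoms: none
Why: Ionic hydrogenation: TFA protonates benzofuran C3 (C8a) to the O- and p-anisyl-stabilised C2 cation, which Et3SiH reduces; the proton can only enter on the face opposite to the side on which the C7b–C8b bridge lies, and the bridge sits on the side that keeps both aryl groups pseudo-axial (no A1,3 strain with the ring-A methoxy group or the peri C–H), so H-8a should end up cis to the two aryl groups (8aS), while C7a settles as the thermodynamic trans isomer (7aS) through reversible acid ionisation of the p-methoxybenzylic C–O bond.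

**Step 8**
Reactants: 14 (7aS,8aS,7bS,8bS)-7a,8a-dihydro-13
Product: 16 hexaacetate of 15 (left-half aryl bromide), via hexaphenol 15 (not isolated)
Conditions: BBr3, CH2Cl2, −78 → 0 °C, aqueous work-up; then Ac2O, pyridine, DMAP (cat.), rt
Reagents that add atoms: acetic anhydride, CC(=O)OC(C)=O
Why: Lewis-acid cleavage of the six aryl methyl ethers at a stage that contains no stilbene (a ring-fused dihydrofuran that opens re-closes to the stable trans form), then peracetylation so that the phenols pass the Heck coupling as base-labile esters; the stereocentres are retained.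

**Step 9**
Reactants: 17 1-bromo-3,5-dimethoxybenzene; 18 3,5-dimethoxybenzoyl chloride
Product: 20 (2-bromo-6-hydroxy-4-methoxyphenyl)(3,5-dimethoxyphenyl)methanone, via methoxy ketone 19 (not isolated)
Conditions: AlCl3, CH2Cl2, 0 °C → rt; then BCl3, 0 °C; aq. HCl work-up
Reagents that add atoms: none
Why: Friedel–Crafts acylation at C2 of the bromodimethoxybenzene (para to one methoxy group and ortho to the other, the site that Vilsmeier formylation of this arene also attacks), followed by chelation-controlled BCl3 cleavage of the methoxy group ortho to the new carbonyl.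

**Step 10**
Reactants: 20 (2-bromo-6-hydroxy-4-methoxyphenyl)(3,5-dimethoxyphenyl)methanone; 21 4-methoxybenzyl chloride
Product: 22 {2-bromo-4-methoxy-6-[(4-methoxybenzyl)oxy]phenyl}(3,5-dimethoxyphenyl)methanone
Conditions: K2CO3, KI (cat.), DMF, 60 °C
Reagents that add atoms: none
Why: Williamson ether synthesis on the ortho-hydroxy ketone; the 4-methoxybenzyl group is not a protecting group here but supplies C7d and its aryl ring.

**Step 11**
Reactants: 22 {2-bromo-4-methoxy-6-[(4-methoxybenzyl)oxy]phenyl}(3,5-dimethoxyphenyl)methanone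
Product: 23 hydrazone of 22
Conditions: N2H4·H2O (excess), AcOH (cat.), n-BuOH, 110 °C
Reagents that add atoms: hydrazine hydrate, NN.O
Why: Condensation of the hindered diaryl ketone with excess hydrazine under forcing conditions; the bromide on the electron-rich ring is not displaced without a metal catalyst.

**Step 12**
Reactants: 23 hydrazone of 22
Product: 26 (2S,3S)-trans-4-bromo-3-(3,5-dimethoxyphenyl)-6-methoxy-2-(4-methoxyphenyl)-2,3-dihydrobenzofuran, via diaryldiazomethane 24 (not isolated), via cis-dihydrobenzofuran 25 (not isolated)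
Conditions: MnO2, CH2Cl2, 0 °C, filtered; Rh2(S-PTAD)4 (1 mol %), CH2Cl2, 0 °C → rt; then TFA, rt
Reagents that add atoms: none
Why: MnO2 dehydrogenation to the diazo compound and Rh(II)-catalysed intramolecular 1,5 C–H insertion of the donor/donor carbene into the benzylic ether C–H bond (established for 2-benzyloxybenzophenone hydrazones, including resveratrol-type 2,3-diaryl-dihydrobenzofurans) give the cis product with C8d (S) set by the chiral carboxylate ligands, and TFA then epimerises C7d to the thermodynamic trans isomer (7dS) by reversible ionisation of the p-methoxybenzylic C–O bond.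

**Step 13**
Reactants: 26 (2S,3S)-trans-4-bromo-3-(3,5-dimethoxyphenyl)-6-methoxy-2-(4-methoxyphenyl)-2,3-dihydrobenzofuran
Product: 28 tetraacetate of 27, via tetraphenol 27 (not isolated)
Conditions: BBr3, CH2Cl2, −78 → 0 °C, aqueous work-up; then Ac2O, pyridine, DMAP (cat.), rt
Reagents that add atoms: acetic anhydride, CC(=O)OC(C)=O
Why: BBr3 ether cleavage before the vinyl group and the stilbene exist (any opening of the dihydrofuran at C7d–O is reversible and returns the trans ring), then peracetylation; C8d is not affected.

**Step 14**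
Reactants: 28 tetraacetate of 27; 29 tributyl(vinyl)stannane
Product: 30 (2S,3S)-trans-4-vinyl tetraacetate (vinyl in place of bromine in 28)
Conditions: Pd(PPh3)4 (5 mol %), toluene, 100 °C
Reagents that add atoms: none
Why: Stille coupling of the aryl bromide with the vinylstannane under neutral conditions that spare the aryl acetates.

**Step 15**
Reactants: 16 hexaacetate of 15; 30 (2S,3S)-trans-4-vinyl tetraacetate
Product: 31 deca-acetate of the target
Conditions: Pd2(dba)3 (2.5 mol %), P(t-Bu)3·HBF4 (10 mol %), Cy2NMe, 1,4-dioxane, 80 °C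
Reagents that add atoms: none
Why: Heck reaction of the aryl bromide with the terminal styrene; β-arylation and syn β-hydride elimination give the E-stilbene, and the hindered amine base leaves the acetates and all six stereocentres untouched.

**Step 16**
Reactants: 31 deca-acetate of the target
Product: 32 CNP0266373.2 (7aS,8aS,7bS,8bS,7dS,8dS; E)
Conditions: K2CO3, MeOH/THF (degassed, argon), 0 °C → rt; AcOH quench
Reagents that add atoms: none
Why: Base-catalysed transesterification of the ten aryl acetates with methanol at or below room temperature, which avoids the acid-induced cyclisation of the stilbene onto the neighbouring resorcinol ring and the opening of the dihydrobenzofurans that Lewis-acid demethylation of the assembled tetramer would risk.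

**Compound list**

1 | 3-hydroxy-5-methoxybenzaldehyde | COc1cc(O)cc(C=O)c1 | starting material
2 | 3-hydroxy-2-iodo-5-methoxybenzaldehyde | COc1cc(O)c(I)c(C=O)c1 | intermediate
3 | 4-ethynylanisole | COc1ccc(C#C)cc1 | starting material
4 | 3-hydroxy-5-methoxy-2-[(4-methoxyphenyl)ethynyl]benzaldehyde | COc1cc(O)c(C#Cc2ccc(OC)cc2)c(C=O)c1 | intermediate
5 | 6-methoxy-2-(4-methoxyphenyl)benzofuran-4-carbaldehyde | COc1ccc(cc1)-c1cc2c(C=O)cc(OC)cc2o1 | intermediate
6 | 3-iodo-6-methoxy-2-(4-methoxyphenyl)benzofuran-4-carbaldehyde | COc1ccc(cc1)-c1oc2cc(OC)cc(C=O)c2c1I | intermediate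
7 | 2-bromo-4,6-dimethoxybenzaldehyde | COc1cc(OC)c(C=O)c(Br)c1 | starting material
8 | 2,4-dimethoxy-6-(4,4,5,5-tetramethyl-1,3,2-dioxaborolan-2-yl)benzaldehyde | COc1cc(OC)c(C=O)c(c1)B1OC(C)(C)C(C)(C)O1 | intermediate
9 | 3-(2-formyl-3,5-dimethoxyphenyl)-6-methoxy-2-(4-methoxyphenyl)benzofuran-4-carbaldehyde | COc1ccc(cc1)-c1oc2cc(OC)cc(C=O)c2c1-c1cc(OC)cc(OC)c1C=O | intermediate
10 | benzofuran-fused tetramethoxy dibenzocycloheptene (cis C7b=C8b alkene; achiral) | COc1ccc(cc1)-c1oc2cc(OC)cc3C=Cc4c(OC)cc(OC)cc4-c1c23 | intermediate
11 | 4-methoxybenzenediazonium tetrafluoroborate | COc1ccc(cc1)[N+]#N.F[B-](F)(F)F | starting material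
12 | (5-bromo-2-methoxyphenyl)boronic acid | COc1ccc(Br)cc1B(O)O | starting material
13 | (7bS,8bS)-cis-7b-(4-methoxyphenyl)-8b-(5-bromo-2-methoxyphenyl)-7b,8b-dihydro-10 | COc1ccc([C@H]2c3c(OC)cc(OC)cc3-c3c(-c4ccc(OC)cc4)oc4cc(OC)cc(c34)[C@H]2c2cc(Br)ccc2OC)cc1 | intermediate
14 | (7aS,8aS,7bS,8bS)-7a,8a-dihydro-13 (trans-dihydrofuran; H-8a cis to the C7b/C8b aryl groups) | COc1ccc([C@H]2c3c(OC)cc(OC)cc3[C@H]3c4c(cc(OC)cc4[C@H]2c2cc(Br)ccc2OC)O[C@@H]3c2ccc(OC)cc2)cc1 | intermediate
15 | hexaphenol of 14 | Oc1ccc([C@H]2c3c(O)cc(O)cc3[C@H]3c4c(cc(O)cc4[C@H]2c2cc(Br)ccc2O)O[C@@H]3c2ccc(O)cc2)cc1 | intermediate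
16 | hexaacetate of 15 (left-half aryl bromide) | CC(=O)Oc1ccc([C@H]2c3c(OC(C)=O)cc(OC(C)=O)cc3[C@H]3c4c(cc(OC(C)=O)cc4[C@H]2c2cc(Br)ccc2OC(C)=O)O[C@@H]3c2ccc(OC(C)=O)cc2)cc1 | intermediate
17 | 1-bromo-3,5-dimethoxybenzene | COc1cc(Br)cc(OC)c1 | starting material
18 | 3,5-dimethoxybenzoyl chloride | COc1cc(cc(OC)c1)C(Cl)=O | starting material
19 | (2-bromo-4,6-dimethoxyphenyl)(3,5-dimethoxyphenyl)methanone | COc1cc(OC)c(C(=O)c2cc(OC)cc(OC)c2)c(Br)c1 | intermediate
20 | (2-bromo-6-hydroxy-4-methoxyphenyl)(3,5-dimethoxyphenyl)methanone | COc1cc(O)c(C(=O)c2cc(OC)cc(OC)c2)c(Br)c1 | intermediate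
21 | 4-methoxybenzyl chloride | COc1ccc(CCl)cc1 | starting material
22 | {2-bromo-4-methoxy-6-[(4-methoxybenzyl)oxy]phenyl}(3,5-dimethoxyphenyl)methanone | COc1ccc(COc2cc(OC)cc(Br)c2C(=O)c2cc(OC)cc(OC)c2)cc1 | intermediate
23 | hydrazone of 22 | COc1ccc(COc2cc(OC)cc(Br)c2C(=NN)c2cc(OC)cc(OC)c2)cc1 | intermediate
24 | diaryldiazomethane from 23 | COc1ccc(COc2cc(OC)cc(Br)c2C(=[N+]=[N-])c2cc(OC)cc(OC)c2)cc1 | intermediate
25 | (2R,3S)-cis-4-bromo-3-(3,5-dimethoxyphenyl)-6-methoxy-2-(4-methoxyphenyl)-2,3-dihydrobenzofuran | Brc1cc(OC)cc2c1[C@H](c1cc(OC)cc(OC)c1)[C@H](c1ccc(OC)cc1)O2 | intermediate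
26 | (2S,3S)-trans-4-bromo-3-(3,5-dimethoxyphenyl)-6-methoxy-2-(4-methoxyphenyl)-2,3-dihydrobenzofuran | Brc1cc(OC)cc2c1[C@H](c1cc(OC)cc(OC)c1)[C@@H](c1ccc(OC)cc1)O2 | intermediate
27 | tetraphenol of 26 | Brc1cc(O)cc2c1[C@H](c1cc(O)cc(O)c1)[C@@H](c1ccc(O)cc1)O2 | intermediate
28 | tetraacetate of 27 | Brc1cc(OC(C)=O)cc2c1[C@H](c1cc(OC(C)=O)cc(OC(C)=O)c1)[C@@H](c1ccc(OC(C)=O)cc1)O2 | intermediate
29 | tributyl(vinyl)stannane | CCCC[Sn](CCCC)(CCCC)C=C | starting material
30 | (2S,3S)-trans-4-vinyl tetraacetate (right-half styrene) | C=Cc1cc(OC(C)=O)cc2c1[C@H](c1cc(OC(C)=O)cc(OC(C)=O)c1)[C@@H](c1ccc(OC(C)=O)cc1)O2 | intermediate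
31 | deca-acetate of the target | CC(=O)Oc1ccc([C@H]2c3c(OC(C)=O)cc(OC(C)=O)cc3[C@H]3c4c(cc(OC(C)=O)cc4[C@H]2c2cc(/C=C/c4cc(OC(C)=O)cc5c4[C@H](c4cc(OC(C)=O)cc(OC(C)=O)c4)[C@@H](c4ccc(OC(C)=O)cc4)O5)ccc2OC(C)=O)O[C@@H]3c2ccc(OC(C)=O)cc2)cc1 | intermediate
32 | CNP0266373.2 (7aS,8aS,7bS,8bS,7dS,8dS; E) | Oc1ccc([C@H]2c3c(O)cc(O)cc3[C@H]3c4c(cc(O)cc4[C@H]2c2cc(/C=C/c4cc(O)cc5c4[C@H](c4cc(O)cc(O)c4)[C@@H](c4ccc(O)cc4)O5)ccc2O)O[C@@H]3c2ccc(O)cc2)cc1 | target

**Step count and risks**

Total: 16 steps. Longest linear sequence: 10 steps (steps 1–8, 15 and 16, from 1).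

Steps most likely to fail:

1. Step 6 (proposed new method). What may go wrong: insertion into the hindered ring-locked stilbene may be slower than direct coupling of the diazonium salt with the boronic acid; the first aryl group may be delivered to C8b instead of C7b; face selection by the ligand may be poor. Fallback with known reactions, making the same two C–aryl bonds one after the other, from 10 back to 13. A Cu/Pd co-catalysed enantioselective syn-arylboration (chiral bisphosphine–copper boryl catalyst, B2pin2, NaOt-Bu, Pd–phosphine co-catalyst, 4-bromo-2-iodoanisole) puts boron on the more electrophilic C7b and the 5-bromo-2-methoxyphenyl group on C8b, giving the cis-7b-boryl-8b-aryl adduct F1. A stereoretentive Suzuki–Miyaura coupling of this secondary benzylic boronate with 4-iodoanisole (Pd2(dba)3, PPh3, Ag2O, DME, 85 °C; the aryl iodide reacts ahead of the aryl bromide) then gives 13.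

2. Step 7. What may go wrong: poor facial selectivity in the protonation of C3, or reductive opening of the benzylic C7a–O bond by excess silane. Fallback that replaces kinetic by thermodynamic control, from 13 back to 14. The reduction is run with a small excess of silane and stopped without regard to the isomer ratio. After removal of the silane the crude dihydrobenzofuran mixture is stirred with TfOH (5 mol %) in HFIP/CH2Cl2 at 0 °C. With no hydride present the C7a–O bond ionises reversibly and the cation sheds and regains the C8a proton through the ring-opened triarylethene phenol F2. C8a and C7a should then equilibrate to the most stable arrangement, expected to be that of 14 (both C7b/C8b aryl groups pseudo-axial, trans-dihydrofuran).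

3. Step 12. What may go wrong: slow C–H insertion of the twisted, doubly ortho-substituted diaryl carbene (azine formation, carbene dimerisation) with erosion of enantioselectivity; sluggish hydrazone formation in step 11 would have the same effect. Fallback by resolution, from 22 back to 26. Phosphazene-base (P4-t-Bu) mediated cyclisation–dehydration of the benzyl ether onto the ketone gives 4-bromo-3-(3,5-dimethoxyphenyl)-6-methoxy-2-(4-methoxyphenyl)benzofuran F3. Ionic hydrogenation (Et3SiH, TFA) followed by acid equilibration gives the racemic trans-dihydrobenzofuran F4. Preparative chiral SFC then delivers 26.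

**Further compounds**

F1 | step 6 | (7bR,8bS)-cis-8b-(5-bromo-2-methoxyphenyl)-7b-(4,4,5,5-tetramethyl-1,3,2-dioxaborolan-2-yl)-7b,8b-dihydro-10 | CC1(C)OB(OC1(C)C)[C@H]1c2c(OC)cc(OC)cc2-c2c(-c3ccc(OC)cc3)oc3cc(OC)cc(c23)[C@H]1c1cc(Br)ccc1OC
F2 | step 7 | (7bS,8bS)-ring-opened triarylethene phenol (C8a=C7a alkene, free OH on ring B; alkene geometry not defined) | COc1ccc([C@H]2c3c(OC)cc(OC)cc3C(=Cc3ccc(OC)cc3)c3c(O)cc(OC)cc3[C@H]2c2cc(Br)ccc2OC)cc1
F3 | step 12 | 4-bromo-3-(3,5-dimethoxyphenyl)-6-methoxy-2-(4-methoxyphenyl)benzofuran | COc1ccc(cc1)-c1oc2cc(OC)cc(Br)c2c1-c1cc(OC)cc(OC)c1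
F4 | step 12 | racemic trans-4-bromo-3-(3,5-dimethoxyphenyl)-6-methoxy-2-(4-methoxyphenyl)-2,3-dihydrobenzofuran | Brc1cc(OC)cc2c1[C@H](c1cc(OC)cc(OC)c1)[C@@H](c1ccc(OC)cc1)O2.Brc1cc(OC)cc2c1[C@@H](c1cc(OC)cc(OC)c1)[C@H](c1ccc(OC)cc1)O2
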